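**Retrosynthetic overview** (labdane numbering C1–C20)

- The C13=C14 enoate comes last, by Horner–Wadsworth–Emmons olefination of a C13 methyl ketone. C8–OH and C9–H are set together by syn hydroboration of a C8=C9 alkene on the face away from the angular methyl. C9–C11 comes from B-alkyl Suzuki coupling of a C9 enol triflate.
- Ring A (C1–C5, C10) is closed onto a preformed ring B by making C1–C10 and C2=C3 in one flask. The C10 enolate of a ring B ketone adds to vinyltriphenylphosphonium bromide, and the ylide so formed olefinates the C3 aldehyde. C2=C3 is hydrogenated afterwards.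
- Enabling feature: C10, the angular-methyl quaternary carbon shared by rings A and B, lies next to C9, which can stay a ketone (so C10 is an enolate carbon) until the side chain is attached. C3 hangs on the quaternary gem-dimethyl carbon C4, so its aldehyde cannot enolize and waits for the ylide.
- C4–C5 comes from a Mukaiyama–Michael addition anti to the C6 silyloxy group of (R)-4-silyloxy-2-methylcyclohexenone. Ring order: B (purchased), then A.

Key step: step 4

Remark: compound 1 is assumed to be purchasable as the (R) enantiomer (both enantiomers of this silyloxy enone are catalogue building blocks); all carbon locants are labdane numbers of the target.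

**Route**

Step 1
Reactants: 1 (R)-4-(tert-butyldimethylsilyloxy)cyclohex-2-en-1-one
Product: 2 (R)-4-(tert-butyldimethylsilyloxy)-2-iodocyclohex-2-en-1-one
Conditions: I2 (1.5 equiv), pyridine/CH2Cl2 (1:1), 0 → 23 °C
Reagents that add atoms: iodine, II
Why: α-Iodination of the enone by the pyridine addition–iodination–elimination sequence should put iodine only on the α-carbon (future C10) and leave the C6 stereocentre untouched.

Step 2
Reactants: 2 (R)-4-(tert-butyldimethylsilyloxy)-2-iodocyclohex-2-en-1-one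
Product: 3 (R)-4-(tert-butyldimethylsilyloxy)-2-methylcyclohex-2-en-1-one
Conditions: Me4Sn (2 equiv), Pd2(dba)3 (2.5 mol%), AsPh3 (10 mol%), CuI (10 mol%), NMP, 60 °C
Reagents that add atoms: tetramethylstannane, C[Sn](C)(C)C
Why: Stille coupling of the α-iodoenone should install the future C20 methyl under neutral conditions that the base-sensitive γ-silyloxy enone tolerates.

Step 3
Reactants: 3 (R)-4-(tert-butyldimethylsilyloxy)-2-methylcyclohex-2-en-1-one; 4 2-methyl-1-(trimethylsilyloxy)prop-1-ene
Product: 5 2-[(1S,6R)-6-(tert-butyldimethylsilyloxy)-2-methyl-3-(trimethylsilyloxy)cyclohex-2-en-1-yl]-2-methylpropanal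
Conditions: 4 (1.5 equiv), TrSbCl6 (5 mol%), CH2Cl2, −78 °C; Et3N quench, filtration through basic alumina, used without further purification
Reagents that add atoms: none
Why: The Mukaiyama–Michael addition with silyl transfer should form the C4–C5 bond and deliver the C9/C10 silyl enol ether regiospecifically; the nucleophile should attack C5 anti to the neighbouring C6 silyloxy group, which sets C5 (C5/C6 trans).

Step 4
Reactants: 5 2-[(1S,6R)-6-(tert-butyldimethylsilyloxy)-2-methyl-3-(trimethylsilyloxy)cyclohex-2-en-1-yl]-2-methylpropanal; 6 triphenyl(vinyl)phosphonium bromide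
Product: 9 (4R,4aR,8aR)-4-(tert-butyldimethylsilyloxy)-5,5,8a-trimethyl-3,4,4a,5,8,8a-hexahydronaphthalen-1(2H)-one, via potassium enolate 7 (not isolated), via phosphonium ylide 8 (not isolated)
Conditions: KOtBu (1.05 equiv), THF, −78 °C, 30 min; then 6 (1.1 equiv) in DMF added slowly, −78 → 23 °C, then 50 °C
Reagents that add atoms: none
Why: Potassium tert-butoxide should cleave the Si–O bond of 5 to give the tetrasubstituted C9/C10 enolate 7 regiospecifically, which adds through C10 to the CH2 terminus of the vinylphosphonium salt (C10–C1 bond) and thereby generates ylide 8 at C2; the ylide then closes ring A by intramolecular Wittig olefination of the C3 aldehyde (6-exo-trig attack of C2 on the carbonyl, oxaphosphetane, loss of Ph3PO), so C2=C3 is necessarily cis inside the new cyclohexene. The closest known reaction type is the Schweizer annulation (Michael-initiated ring closure of keto-carbonyl enolates with vinyltriphenylphosphonium bromide), here fed by an enolate released from a silyl enol ether. The new quaternary stereocentre C10 is controlled by the adjacent C5 substituent: A(1,2) strain with the C10 methyl turns the bulky C5 group pseudoaxial, so the acceptor approaches the enolate anti to it (the trans outcome known for 2-methyl-3-substituted cyclohexanone enolates and for three-component enone couplings), which puts C1 trans to C4 and should give the trans-fused decalin with the C10 methyl axial. The step needs C- over O-alkylation and no enolate equilibration to C8, secured by the soft Michael acceptor and by making the enolate from the silyl enol ether without a proton source. Chemoselectivity of the olefination is built in: the aldehyde cannot enolize (C4 is quaternary) and so cannot quench the ylide, and the C9 ketone could react only by forming a four-membered ring.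

Step 5
Reactants: 9 (4R,4aR,8aR)-4-(tert-butyldimethylsilyloxy)-5,5,8a-trimethyl-3,4,4a,5,8,8a-hexahydronaphthalen-1(2H)-one
Product: 10 (4R,4aR,8aR)-4-(tert-butyldimethylsilyloxy)-5,5,8a-trimethyloctahydronaphthalen-1(2H)-one
Conditions: H2 (1 atm), 10% Pd/C, EtOAc, 23 °C
Reagents that add atoms: none
Why: Heterogeneous hydrogenation should saturate the cis-disubstituted C2=C3 alkene and leave the hindered ketone and the silyl ether alone.

Step 6
Reactants: 10 (4R,4aR,8aR)-4-(tert-butyldimethylsilyloxy)-5,5,8a-trimethyloctahydronaphthalen-1(2H)-one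
Product: 12 (4R,4aR,8aR)-4-(tert-butyldimethylsilyloxy)-2,5,5,8a-tetramethyloctahydronaphthalen-1(2H)-one (C8 epimers), via lithium enolate 11 (not isolated)
Conditions: LDA (1.1 equiv), THF, −78 °C; MeI (1.5 equiv), −78 → 0 °C
Reagents that add atoms: iodomethane, CI
Why: Enolate alkylation can occur only at C8 because C10 is quaternary, so it should install the future C17 methyl; the C8 configuration does not matter because C8 becomes sp2 in the next step.

Step 7
Reactants: 12 (4R,4aR,8aR)-4-(tert-butyldimethylsilyloxy)-2,5,5,8a-tetramethyloctahydronaphthalen-1(2H)-one (C8 epimers)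
Product: 14 (4R,4aR,8aR)-4-(tert-butyldimethylsilyloxy)-2,5,5,8a-tetramethyl-3,4,4a,5,6,7,8,8a-octahydronaphthalen-1-yl trifluoromethanesulfonate, via potassium enolate 13 (not isolated)
Conditions: KHMDS (1.3 equiv), THF, −78 → 0 °C; PhNTf2 (1.3 equiv), −78 → 23 °C
Reagents that add atoms: N-phenylbis(trifluoromethanesulfonimide), O=S(=O)(N(c1ccccc1)S(=O)(=O)C(F)(F)F)C(F)(F)F
Why: O-Triflation of the only possible enolate (towards C8) should give the tetrasubstituted C8=C9 enol triflate, as is routine for 2,2,6-trisubstituted cyclohexanones.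

Step 8
Reactants: 14 (4R,4aR,8aR)-4-(tert-butyldimethylsilyloxy)-2,5,5,8a-tetramethyl-3,4,4a,5,6,7,8,8a-octahydronaphthalen-1-yl trifluoromethanesulfonate; 15 2-methyl-2-vinyl-1,3-dioxolane
Product: 17 2-[2-[(4R,4aR,8aR)-4-(tert-butyldimethylsilyloxy)-2,5,5,8a-tetramethyl-3,4,4a,5,6,7,8,8a-octahydronaphthalen-1-yl]ethyl]-2-methyl-1,3-dioxolane, via B-alkyl-9-BBN 16 (not isolated)
Conditions: 15 (2 equiv), 9-BBN-H (2 equiv), THF, 0 → 23 °C; then 14, Pd(dppf)Cl2 (10 mol%), AsPh3 (10 mol%), Cs2CO3 (3 equiv), DMF/H2O, 60 °C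
Reagents that add atoms: none
Why: Anti-Markovnikov hydroboration of 15 followed by B-alkyl Suzuki–Miyaura coupling with the enol triflate should form the C9–C11 bond and bring in C11–C13 and C16 with the ketone masked.

Step 9
Reactants: 17 2-[2-[(4R,4aR,8aR)-4-(tert-butyldimethylsilyloxy)-2,5,5,8a-tetramethyl-3,4,4a,5,6,7,8,8a-octahydronaphthalen-1-yl]ethyl]-2-methyl-1,3-dioxolane
Product: 19 2-[2-[(1S,2S,4R,4aR,8aR)-4-(tert-butyldimethylsilyloxy)-2-hydroxy-2,5,5,8a-tetramethyldecahydronaphthalen-1-yl]ethyl]-2-methyl-1,3-dioxolane, via C8 alkylborane 18 (not isolated)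
Conditions: BH3·THF (5 equiv), THF, 0 → 40 °C; then 3 M NaOH, 30% H2O2, 0 → 40 °C
Reagents that add atoms: hydrogen peroxide, OO
Why: Syn hydroboration of the tetrasubstituted C8=C9 alkene should place boron on the less hindered C8 (C9 is neopentylic) and add from the face opposite the axial C10 methyl, so that oxidation with retention sets C8 (OH) and C9 (H) together, cis to each other.

Step 10
Reactants: 19 2-[2-[(1S,2S,4R,4aR,8aR)-4-(tert-butyldimethylsilyloxy)-2-hydroxy-2,5,5,8a-tetramethyldecahydronaphthalen-1-yl]ethyl]-2-methyl-1,3-dioxolane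
Product: 20 4-[(1S,2S,4R,4aR,8aR)-2,4-dihydroxy-2,5,5,8a-tetramethyldecahydronaphthalen-1-yl]butan-2-one
Conditions: 3 M HCl (aq)/THF (1:2), 40 °C
Reagents that add atoms: water, O
Why: Aqueous acid should hydrolyse the dioxolane to the methyl ketone and cleave the secondary silyl ether in the same operation, the aqueous medium disfavouring dehydration of the tertiary alcohol.

Step 11
Reactants: 20 4-[(1S,2S,4R,4aR,8aR)-2,4-dihydroxy-2,5,5,8a-tetramethyldecahydronaphthalen-1-yl]butan-2-one
Product: 21 methyl (2E)-5-[(1S,2S,4R,4aR,8aR)-2,4-dihydroxy-2,5,5,8a-tetramethyldecahydronaphthalen-1-yl]-3-methylpent-2-enoate (CNP0289884.1)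
Conditions: (MeO)2P(O)CH2CO2Me (5 equiv), NaH (7 equiv), THF, 0 → 65 °C
Reagents that add atoms: trimethyl phosphonoacetate, COC(=O)CP(=O)(OC)OC
Why: Horner–Wadsworth–Emmons olefination of the unhindered methyl ketone should give the trisubstituted enoate with the E isomer favoured (ester anti to the larger C12 chain); the free hydroxyls are only deprotonated reversibly and the minor Z isomer would be removed by chromatography.

**Compound list**

1 | (R)-4-(tert-butyldimethylsilyloxy)cyclohex-2-en-1-one | O=C1C=C[C@H](O[Si](C)(C)C(C)(C)C)CC1 | starting material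
2 | (R)-4-(tert-butyldimethylsilyloxy)-2-iodocyclohex-2-en-1-one | O=C1C(I)=C[C@H](O[Si](C)(C)C(C)(C)C)CC1 | intermediate
3 | (R)-4-(tert-butyldimethylsilyloxy)-2-methylcyclohex-2-en-1-one | CC1=C[C@H](O[Si](C)(C)C(C)(C)C)CCC1=O | intermediate
4 | 2-methyl-1-(trimethylsilyloxy)prop-1-ene | CC(C)=CO[Si](C)(C)C | starting material
5 | 2-[(1S,6R)-6-(tert-butyldimethylsilyloxy)-2-methyl-3-(trimethylsilyloxy)cyclohex-2-en-1-yl]-2-methylpropanal (side chain trans to OTBS) | C[Si](C)(C)OC1=C(C)[C@@H](C(C)(C)C=O)[C@H](O[Si](C)(C)C(C)(C)C)CC1 | intermediate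
6 | triphenyl(vinyl)phosphonium bromide | C=C[P+](c1ccccc1)(c1ccccc1)c1ccccc1.[Br-] | starting material
7 | potassium (3S,4R)-4-(tert-butyldimethylsilyloxy)-2-methyl-3-(2-methyl-1-oxopropan-2-yl)cyclohex-1-en-1-olate | [K+].[O-]C1=C(C)[C@@H](C(C)(C)C=O)[C@H](O[Si](C)(C)C(C)(C)C)CC1 | intermediate
8 | 2-[(1R,2R,6R)-6-(tert-butyldimethylsilyloxy)-2-methyl-3-oxo-2-[2-(triphenyl-λ5-phosphanylidene)ethyl]cyclohexyl]-2-methylpropanal | O=C1CC[C@@H](O[Si](C)(C)C(C)(C)C)[C@H](C(C)(C)C=O)[C@@]1(C)CC=P(c1ccccc1)(c1ccccc1)c1ccccc1 | intermediate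
9 | (4R,4aR,8aR)-4-(tert-butyldimethylsilyloxy)-5,5,8a-trimethyl-3,4,4a,5,8,8a-hexahydronaphthalen-1(2H)-one (trans-fused) | O=C1CC[C@@H](O[Si](C)(C)C(C)(C)C)[C@@H]2C(C)(C)C=CC[C@@]12C | intermediate
10 | (4R,4aR,8aR)-4-(tert-butyldimethylsilyloxy)-5,5,8a-trimethyloctahydronaphthalen-1(2H)-one | O=C1CC[C@@H](O[Si](C)(C)C(C)(C)C)[C@@H]2C(C)(C)CCC[C@@]12C | intermediate
11 | lithium (4R,4aR,8aR)-4-(tert-butyldimethylsilyloxy)-5,5,8a-trimethyl-3,4,4a,5,6,7,8,8a-octahydronaphthalen-1-olate | [Li+].[O-]C1=CC[C@@H](O[Si](C)(C)C(C)(C)C)[C@@H]2C(C)(C)CCC[C@@]12C | intermediate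
12 | (4R,4aR,8aR)-4-(tert-butyldimethylsilyloxy)-2,5,5,8a-tetramethyloctahydronaphthalen-1(2H)-one (mixture of C8 epimers) | O=C1C(C)C[C@@H](O[Si](C)(C)C(C)(C)C)[C@@H]2C(C)(C)CCC[C@@]12C | intermediate
13 | potassium (4R,4aR,8aR)-4-(tert-butyldimethylsilyloxy)-2,5,5,8a-tetramethyl-3,4,4a,5,6,7,8,8a-octahydronaphthalen-1-olate | [K+].[O-]C1=C(C)C[C@@H](O[Si](C)(C)C(C)(C)C)[C@@H]2C(C)(C)CCC[C@@]12C | intermediate
14 | (4R,4aR,8aR)-4-(tert-butyldimethylsilyloxy)-2,5,5,8a-tetramethyl-3,4,4a,5,6,7,8,8a-octahydronaphthalen-1-yl trifluoromethanesulfonate | CC1=C(OS(=O)(=O)C(F)(F)F)[C@]2(C)CCCC(C)(C)[C@H]2[C@H](O[Si](C)(C)C(C)(C)C)C1 | intermediate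
15 | 2-methyl-2-vinyl-1,3-dioxolane | C=CC1(C)OCCO1 | starting material
16 | 9-[2-(2-methyl-1,3-dioxolan-2-yl)ethyl]-9-borabicyclo[3.3.1]nonane | CC1(CCB2C3CCCC2CCC3)OCCO1 | intermediate
17 | 2-[2-[(4R,4aR,8aR)-4-(tert-butyldimethylsilyloxy)-2,5,5,8a-tetramethyl-3,4,4a,5,6,7,8,8a-octahydronaphthalen-1-yl]ethyl]-2-methyl-1,3-dioxolane | CC1=C(CCC3(C)OCCO3)[C@]2(C)CCCC(C)(C)[C@H]2[C@H](O[Si](C)(C)C(C)(C)C)C1 | intermediate
18 | C8 alkylborane from syn addition of H–BH2 to 17 (BH2 on C8 and H on C9, both on the face opposite the C10 methyl) | CC1(CC[C@H]2[C@]3(C)CCCC(C)(C)[C@H]3[C@H](O[Si](C)(C)C(C)(C)C)C[C@]2(C)B)OCCO1 | intermediate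
19 | 2-[2-[(1S,2S,4R,4aR,8aR)-4-(tert-butyldimethylsilyloxy)-2-hydroxy-2,5,5,8a-tetramethyldecahydronaphthalen-1-yl]ethyl]-2-methyl-1,3-dioxolane | CC1(CC[C@H]2[C@]3(C)CCCC(C)(C)[C@H]3[C@H](O[Si](C)(C)C(C)(C)C)C[C@]2(C)O)OCCO1 | intermediate
20 | 4-[(1S,2S,4R,4aR,8aR)-2,4-dihydroxy-2,5,5,8a-tetramethyldecahydronaphthalen-1-yl]butan-2-one | CC(=O)CC[C@H]1[C@]2(C)CCCC(C)(C)[C@H]2[C@H](O)C[C@]1(C)O | intermediate
21 | methyl (2E)-5-[(1S,2S,4R,4aR,8aR)-2,4-dihydroxy-2,5,5,8a-tetramethyldecahydronaphthalen-1-yl]-3-methylpent-2-enoate (CNP0289884.1) | COC(=O)/C=C(\C)CC[C@H]1[C@]2(C)CCCC(C)(C)[C@H]2[C@H](O)C[C@]1(C)O | target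

**Step count and risks**

Total step count: 11. Longest linear sequence: 11 steps (1 → 21); fragments 4, 6 and 15 are purchased.

Steps most likely to fail:

1. Step 4 (key step). C-alkylation at the congested tetrasubstituted enolate may be slow, so that retro-Michael loss of the isobutyraldehyde unit or addition of the ylide to a second molecule of the phosphonium salt competes, and facial selectivity at C10 may erode. The fallback sets out from 5 and splits the event into three known reactions. The enolate released from 5 with KOtBu is C-allylated with allyl iodide at −78 °C, anti to the C5 substituent, to give 2-[(1R,2R,6R)-2-allyl-6-(tert-butyldimethylsilyloxy)-2-methyl-3-oxocyclohexyl]-2-methylpropanal F1. The neopentyl aldehyde is then methylenated selectively with Ph3P=CH2 (the hindered C9 ketone is left) to give (2R,3R,4R)-2-allyl-4-(tert-butyldimethylsilyloxy)-2-methyl-3-(2-methylbut-3-en-2-yl)cyclohexan-1-one F2. Ring-closing metathesis (Grubbs second-generation catalyst, CH2Cl2, 40 °C) then forms C2=C3 and comes back to the route at 9.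

2. Step 3. Bond formation between the fully substituted nucleophile carbon and the β-carbon flanked by the silyloxy group may stall, with desilylation of the nucleophile or loss of silanol from the enone taking over. The fallback sets out from 3 and uses the more nucleophilic ketene silyl acetal 1-methoxy-2-methyl-1-(trimethylsilyloxy)prop-1-ene under the same silyl-transfer catalysis. This gives methyl 2-[(1S,6R)-6-(tert-butyldimethylsilyloxy)-2-methyl-3-(trimethylsilyloxy)cyclohex-2-en-1-yl]-2-methylpropanoate F3. DIBAL-H (1.1 equiv, CH2Cl2, −78 °C) then reduces the hindered ester to the aldehyde and comes back to the route at 5.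

3. Step 9. Hydroboration of the tetrasubstituted alkene may be slow, may deliver boron to C9 instead of C8, or the borane may migrate on warming. The fallback sets out from 17. Epoxidation with mCPBA on the face away from the C10 methyl gives the 8,9-epoxide F4. Reductive opening with Cp2TiCl (from Cp2TiCl2 and Zn) and 1,4-cyclohexadiene (Nugent–RajanBabu conditions) should cleave the more congested C9–O bond, and the tertiary C9 radical should take hydrogen from the open face. This keeps the C8 oxygen in place and comes back to the route at 19.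

Further compounds
F1 | step 4 | 2-[(1R,2R,6R)-2-allyl-6-(tert-butyldimethylsilyloxy)-2-methyl-3-oxocyclohexyl]-2-methylpropanal | O=C1CC[C@@H](O[Si](C)(C)C(C)(C)C)[C@H](C(C)(C)C=O)[C@@]1(C)CC=C
F2 | step 4 | (2R,3R,4R)-2-allyl-4-(tert-butyldimethylsilyloxy)-2-methyl-3-(2-methylbut-3-en-2-yl)cyclohexan-1-one | O=C1CC[C@@H](O[Si](C)(C)C(C)(C)C)[C@H](C(C)(C)C=C)[C@@]1(C)CC=C
F3 | step 3 | methyl 2-[(1S,6R)-6-(tert-butyldimethylsilyloxy)-2-methyl-3-(trimethylsilyloxy)cyclohex-2-en-1-yl]-2-methylpropanoate | C[Si](C)(C)OC1=C(C)[C@@H](C(C)(C)C(=O)OC)[C@H](O[Si](C)(C)C(C)(C)C)CC1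
F4 | step 9 | 8,9-epoxide of 17 (oxygen on the face opposite the C10 methyl) | CC1(OCCO1)CC[C@]23O[C@@]2(C)C[C@@H](O[Si](C)(C)C(C)(C)C)[C@@H]4C(C)(C)CCC[C@@]34C
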